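One charge goes in by different routes.

| flask | first end groups | second end groups | time | remark |
|---|---|---|---|---|
| birch | 20 mM | 20.0 mM (in portions, 3, over 20 h) | 30 h | first portion at the start, last at 20 h |
| oak | 20 mM | 20.0 mM (fed, over 20 h) | 30 h | all else is in the flask from the start; the feed brings no volume worth counting |
| elm | 20 mM (fed, over 20 h) | 20.0 mM | 30 h | all else is in the flask from the start; the feed brings no volume worth counting |
| alder | 20 mM | 20.0 mM (fed, over 2.0 h) | 30 h | all else is in the flask from the start; the feed brings no volume worth counting |
| maple | 20 mM | 20.0 mM | 30 h | everything together at the start |

    first end groups + second end groups ⇌ links + released group (K1 = 2.6, k1 = 0.14 M⁻¹ min⁻¹)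
    first end groups + links → side product (k2 = 0.060 M⁻¹ min⁻¹)
    crystals ⇌ links, rate k3*(cs3 - [links]) while solid is left; crystals form when [links] > cs3 (cs3 = 2.6 mM, k3 = 0.026 min⁻¹)
    second end groups + links → over-reaction product (k4 = 0.0030 M⁻¹ min⁻¹)

- percentages count the first end groups that a species holds: one side product counts as two
- links is meant together with its crystals
- solid, in amounts per volume of the solution: crystals
- run time (birch): 30 h

1. the best flask by share of links in links plus side product; "all alike" if 1.5 percentage points covers them all (birch / oak / elm / alder / maple / all alike)
2. share of links in links plus side product at the end, birch
3. share of links in links plus side product at the end, oak
4. share of links in links plus side product at the end, elm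
5. share of links in links plus side product at the end, alder
6. share of links in links plus side product at the end, maple

I count what is left of the first end groups, rung by rung. Exchange with the crystals comes first, at 38.5 min. Next comes link-making: at equal charges, 5.95 h is the second-order half-life, and the fraction left after time t is one over one plus t divided by that half-life. Since exchange far outruns link-making, I hold dissolved [links] at 2.6 mM once crystals appear. The next rung is 107 h, the side time: one over k2 times the solubility, the pseudo-first-order time for first end groups meeting dissolved links. It is longer than the run, so side product is a slow leak. The last rung is step 4: in maple, with the other concentrations as charged, dissolved links has a half-life of 190 h by this step alone, longer than the side time and long against 30 h, so I drop it. I also drop the back reaction, which is my own simplification.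

Each side product holds two first end groups, so side product in percent is twice the exposure over the side time, exposure being the hours of full charge, the fraction left summed over time. For maple, the fraction left at the end is 16.6% and the exposure is 10.7 h, which gives 20.0% side product and a share of 76.0%. Alder's feed of 2.0 h is shorter than the half-life, so I give it 76.0% too. For elm, I use the mean age of the fed first end groups, 20.0 h: the fraction left is 22.9%, the exposure 8.76 h, the side product 16.4% and the share 78.7%. In oak and birch the second end groups arrive on average 10.0 h after the start, longer than the half-life, so I give only a bound, the share I reckoned for maple: oak below 76.0% and birch below 76.0%.

The forecast picks elm, with 66% for birch, 68% for oak, 78% for elm, 70% for alder and 70% for maple, on the ground that “side product depends mainly on how much first end groups stay in solution over time”. Its maple lies below mine.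

The simulation gives elm as best, with 62.1% for birch, 67.1% for oak, 78.9% for elm, 74.5% for alder and 74.5% for maple. Elm leads maple by 4.4 percentage points, and elm's share has moved by 5 points with second end groups at 16.5 mM or 25.3 mM, the other charges and the time held. With dissolved [links] taken at the solubility, side product at the end, times half the side time, reads as 15.7 h of exposure in birch, 11.2 h in maple and 8.42 h in elm. At 300 h, past the side time, elm's share stands at 23.0%.

The rate constants are those of an exercise; what happens was integrated by code.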